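## The problem

The target, (2S,4R,5R,6S,7R,8S)-2α,6α-diacetoxy-4α,5β-epoxygermacra-1(10)E,11(13)-dien-12,8α-olide, is a ten-membered carbocycle (C1–C10) with an α-methylene γ-lactone trans-fused across C7–C8. Closing a ten-membered ring by bond formation costs strain and entropy. The ring also needs an E-trisubstituted C1=C10 alkene and, latent in the trans epoxide, an E-trisubstituted C4=C5 alkene. Of the six stereocentres, C6, C7 and C8 are contiguous. If the macrocycle is folded into a trans-decalin by a C5–C10 bond, their three substituents are all equatorial, so a quaternary C10 can control them under thermodynamic conditions. The C6 hydroxyl can then direct the C4–C5 epoxidation, whereas C2 is remote and must be set by ring conformation or by inversion. The acrylate is a Michael acceptor towards hydrides, fluoride, amide bases and phosphines. The vinyl epoxide cyclises across the ring under acid, the allylic acetates do not survive base, and a germacra-1(10),4-diene undergoes Cope rearrangement on heating. The enabling feature is the run of six ring atoms C10=C1–C2(O)–C3–C4(–O–)C5. Written as the trienol ether C10=C1–C2(OSi)=C3–C4=C5, it is the open form of a 2-silyloxycyclohexa-1,3-diene (ring A of a eudesmane) closed by the C5–C10 bond.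

## Retrosynthesis

**End game, 33 back to 30.** The C6 acetate of 33 is cut first, then the epoxide oxygen of 32, then the silyl ether of 31. Epoxidation is placed between the two acylations so that only the C6 hydroxyl is free to direct the oxidant to C4=C5 while the C2 oxygen, allylic to C1=C10, is already capped. The forward steps must be mild and non-acidic because of the vinyl epoxide.

**C2 acetate and methylene, 30 back to 25.** The C2–O bond of 30 is cut with inversion to the 2β-alcohol 29 (Mitsunobu). The C11=C13 bond is cut to the Mannich base 27 and the plain lactone 26, and the carbinol hydrogen is removed to give ketone 25. Ring-periphery hydride attack on 25 is expected to give the pseudo-axial 2β-alcohol, so inversion with acetic acid is planned rather than direct acetylation. The acrylate is introduced only here, after the photochemistry, the fluoride step and the borohydride step, and before any acetate is present.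

**Key cut, 25 back to 23.** Ketone 25 is the hydrolysis product of trienol ether 24. Re-forming the C5–C10 bond of 24 gives the trans-fused hexalin 23. Against a macrocyclisation, this cut pays the ring strain with light and fixes both trisubstituted alkene geometries in one conrotatory event. The precursor is a rigid decalin in which every stereocentre is conformationally defined. The forward reaction must give the triene without secondary photochemistry or thermal reclosure.

**Ring A functionality, 23 back to 18.** The dienol ether 23 comes from the kinetic C1 enolate of enone 22. Enone 22 comes from alcohol 20 by oxidation and dehydrogenation, and 20 from alkene 18 by hydroboration. The C1=C2 alkene of 18 is the natural by-product of the Claisen step below and is inert through ring-B construction, so ring A needs no protecting group. Because C10 is quaternary, dehydrogenation of the C2 ketone can only give the C3=C4 enone.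

**C6 carbinol, 18 back to 16.** The silyl ether is removed and the C6–H bond cut to ketone 16. The forward reduction must deliver the equatorial 6α-alcohol, against the kinetic preference of hydride reagents, so a single-electron reduction is chosen.

**Ring B, 16 back to 13.** The lactone C12–O bond and the C7–C8 bond are cut, giving a C8 aldehyde and a C6 ketone that carries the succinate-derived chain (after removal of the acetal in 13). Only the C7–C8 aldol can give a six-membered ring. It places oxygen on C8 and the ester γ to it, so the 12,8-olide forms regiospecifically and C6 stays a ketone. A 1,3-dione route would leave the two oxygens undifferentiated. The forward reaction is reversible, so C7 and C8 settle equatorial.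

**Side chain, 13 back to 9.** The C7–C11 bond is cut (alkylation of methyl ketone 11 with ethyl bromoacetate 12). The C6–C7 bond is cut (methyl Grignard on Weinreb amide 10, made from ester 9). The aldehyde is carried as a dioxolane through these steps.

**Quaternary C10, 9 back to 5.** The acetal is removed to give aldehyde 8, and the C9–C10 bond is cut by a retro-Claisen rearrangement to allylic alcohol 5 and ethyl vinyl ether 6. A conjugate addition to enone 4 was the neighbouring option, but it is expected to enter trans to the C4 methyl and would give the wrong relative configuration for a trans-decalin. The sigmatropic shift delivers C9 to the face of the C2–O bond.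

**Ring A, 5 back to 1 and 2.** Alcohol 5 comes from enone 4 by 1,2-reduction. Cutting C1=C10 (aldol condensation) and C4–C5 (Michael addition) gives ethyl acetoacetate 1 and (E)-pent-3-en-2-one 2, through adduct 3. The only element of absolute control in the whole route is the methyl-bearing C4 set in this Michael addition. It relays to C2, then to C10, and is erased when the C3=C4 alkene is made.

## Roads not taken

**Alternative 1:** SmI2 pinacol macrocyclisation at the epoxide carbons. The cut is C4–C5. Divalent samarium would couple a C5 aldehyde with a C4 methyl ketone in an open chain and close the ten-membered ring as the cis-diol A1. The merits are real. The bond formed joins the two epoxide carbons, the diol is one sulfonylation/displacement from the epoxide, the chain can be assembled convergently, and the conversion is not limited by a photostationary state. In convergence and scalability this road is as good as or better than the chosen one. Its weak points for this target: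
- A ketone–aldehyde pinacol must form a strained ten-membered ring and set two stereocentres at once, both of which must be right for the trans epoxide.
- C2, C6, C7, C8 and the E-C1=C10 alkene must each be installed separately in an acyclic precursor.
- The protecting-group load is heavy (two PMB ethers, two silyl ethers) and the C12 alcohol must still be oxidised to the lactone.

Against this the chosen plan sets one pericyclic event that fixes both alkene geometries, and ring-B stereocentres that arise under thermodynamic control in a rigid decalin.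

**Alternative 2:** Anionic oxy-Cope ring expansion. The [3,3] shift of a potassium trans-1,2-dialkenylcyclohexanolate breaks C5–C10 (the same bond as here) and forms C2–C3. The C10 enolate is trapped as enol triflate A2, which a methyl cross-coupling would convert into the C10 methyl alkene. This step is irreversible, thermal and well precedented for germacranes. A chair transition state transmits the C2 configuration and the 4E geometry. In conversion it is probably the more reliable ring expansion. The weak points lie before and after it: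
- The substrate is a tertiary divinylcyclohexanol carrying five stereocentres and a geometrically defined alkoxyvinyl group.
- The enolate geometry at the moment of triflation decides the C1=C10 geometry.
- The C10 methyl and the lactone oxidation state need further steps.

The chosen plan answers with a precursor made by annulation from two cheap carbonyl compounds, and with C14 and the C2 oxygen already in place when the ring opens.

**Alternative 3:** Nickel reductive vinyl–alkyl coupling closing C9–C10. A nickel catalyst (for example NiBr2·glyme with a bipyridine ligand) and zinc would join a C10 vinyl bromide and a C9 primary iodide of one chain to give A3 with retention of alkene geometry. The conditions are mild, tolerate the acetate and silyl ethers, and the alkene geometries are set beforehand by standard olefinations. In modularity and freedom from conformational guesswork it is the better road. Its weak points: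
- A catalytic sp2–sp3 coupling must win against oligomerisation, protodehalogenation and β-hydride elimination while forming a ten-membered ring at high dilution.
- All five stereocentres and both E-trisubstituted alkenes must be carried through the longest acyclic sequence of the three.

The chosen plan has to set against this a shorter, annulation-based build-up and a ring opening with no entropic penalty. The price is a photochemical step that must be stopped at partial conversion.

Key step: step 14

## Route

Assumption 1: bicyclic and ten-membered compounds carry eudesmane/germacrane locants (C14 on C10, C15 on C4, C11–C13 on C7), and α/β refer to the drawing in which C14 is β.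

Assumption 2: the cinchona pseudoenantiomer that gives adduct 3 with the 3R configuration is used in step 1.

Step 1
Reactants: 1 ethyl acetoacetate; 2 (E)-pent-3-en-2-one
Product: 4 ethyl (1S,6R)-2,6-dimethyl-4-oxocyclohex-2-ene-1-carboxylate, via Michael adduct 3 (not isolated)
Conditions: 9-amino-9-deoxy-epi-cinchona primary amine (20 mol %), TFA (40 mol %), toluene, rt; then p-TsOH·H2O (10 mol %), toluene, reflux, Dean–Stark
Reagents that add atoms: none
Why: Iminium-catalysed asymmetric Michael addition of the β-keto ester to the enone sets the methyl-bearing carbon (catalyst control); the acid-promoted aldol condensation of the methyl ketone onto the keto-ester carbonyl (Robinson-type annulation, as for Hagemann's ester) closes the ring, and the ester-bearing carbon equilibrates trans to the methyl group.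

Step 2
Reactants: 4 ethyl (1S,6R)-2,6-dimethyl-4-oxocyclohex-2-ene-1-carboxylate
Product: 5 ethyl (1S,4S,6R)-4-hydroxy-2,6-dimethylcyclohex-2-ene-1-carboxylate
Conditions: NaBH4, CeCl3·7H2O, MeOH, −78 °C
Reagents that add atoms: none
Why: Luche 1,2-reduction; axial hydride attack on the half-chair with the C6 methyl equatorial should give the pseudo-equatorial alcohol cis to that methyl, as with other 5-substituted cyclohexenones, and the ester is untouched.

Step 3
Reactants: 5 ethyl (1S,4S,6R)-4-hydroxy-2,6-dimethylcyclohex-2-ene-1-carboxylate; 6 ethyl vinyl ether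
Product: 8 ethyl (1S,2S,6R)-2,6-dimethyl-2-(2-oxoethyl)cyclohex-3-ene-1-carboxylate, via allyl vinyl ether 7 (not isolated)
Conditions: 6 (solvent), Hg(OAc)2 (10 mol %), reflux; concentrate; xylene, 180 °C, sealed tube
Reagents that add atoms: none
Why: Mercury-catalysed transvinylation followed by Claisen rearrangement; the [3,3] shift is suprafacial, so the new C–C bond of the quaternary carbon (eudesmane C10) forms on the face the oxygen leaves, cis to the C6 methyl and trans to the ester, which puts all large groups equatorial.

Step 4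
Reactants: 8 ethyl (1S,2S,6R)-2,6-dimethyl-2-(2-oxoethyl)cyclohex-3-ene-1-carboxylate
Product: 9 ethyl (1S,2S,6R)-2-(1,3-dioxolan-2-ylmethyl)-2,6-dimethylcyclohex-3-ene-1-carboxylate
Conditions: HOCH2CH2OH, PPTS (cat.), benzene, reflux, Dean–Stark
Reagents that add atoms: ethylene glycol, OCCO
Why: Acetalisation masks the aldehyde for the organometallic and enolate steps that follow.

Step 5
Reactants: 9 ethyl (1S,2S,6R)-2-(1,3-dioxolan-2-ylmethyl)-2,6-dimethylcyclohex-3-ene-1-carboxylate
Product: 10 (1S,2S,6R)-2-(1,3-dioxolan-2-ylmethyl)-N-methoxy-N,2,6-trimethylcyclohex-3-ene-1-carboxamide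
Conditions: MeNH(OMe)·HCl, i-PrMgCl, THF, −20 → 0 °C
Reagents that add atoms: N,O-dimethylhydroxylamine hydrochloride, CNOC.Cl
Why: Aminolysis of the hindered ester by the magnesium amide gives the Weinreb amide; the all-equatorial stereocentre α to the carbonyl is the thermodynamic one and should be retained.

Step 6
Reactants: 10 (1S,2S,6R)-2-(1,3-dioxolan-2-ylmethyl)-N-methoxy-N,2,6-trimethylcyclohex-3-ene-1-carboxamide
Product: 11 1-[(1S,2S,6R)-2-(1,3-dioxolan-2-ylmethyl)-2,6-dimethylcyclohex-3-en-1-yl]ethan-1-one
Conditions: MeMgBr, THF, 0 °C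
Reagents that add atoms: methylmagnesium bromide, C[Mg]Br
Why: Weinreb ketone synthesis; the chelated tetrahedral intermediate prevents over-addition, and the new methyl group is C7.

Step 7
Reactants: 11 1-[(1S,2S,6R)-2-(1,3-dioxolan-2-ylmethyl)-2,6-dimethylcyclohex-3-en-1-yl]ethan-1-one; 12 ethyl bromoacetate
Product: 13 ethyl 4-[(1S,2S,6R)-2-(1,3-dioxolan-2-ylmethyl)-2,6-dimethylcyclohex-3-en-1-yl]-4-oxobutanoate
Conditions: LDA, THF, −78 °C; then 12, DMPU, −78 → −40 °C
Reagents that add atoms: none
Why: Kinetic deprotonation should occur at the methyl group rather than at the hindered ring methine, and SN2 alkylation of that enolate forms C7–C11.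

Step 8
Reactants: 13 ethyl 4-[(1S,2S,6R)-2-(1,3-dioxolan-2-ylmethyl)-2,6-dimethylcyclohex-3-en-1-yl]-4-oxobutanoate
Product: 16 6-oxo-13-nor-4βH,5αH,7αH-eudesm-1-en-12,8α-olide, via keto aldehyde 14 (not isolated), via aldol adduct 15 (not isolated)
Conditions: 1 M HCl, THF, rt; then K2CO3, EtOH, 0 °C → rt; then PPTS, toluene, 60 °C
Reagents that add atoms: water, O
Why: Acetal hydrolysis, then a reversible intramolecular aldol addition of the C7 enolate to the C8 aldehyde (6-exo-trig, the only six-membered mode) closes ring B; under equilibration the C8 hydroxyl should sit equatorial (the axial epimer clashes with C14), the C7 chain equatorial and the ring fusion trans, and 5-exo-trig lactonisation traps this isomer as the trans-fused 12,8-olide.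

Step 9
Reactants: 16 6-oxo-13-nor-4βH,5αH,7αH-eudesm-1-en-12,8α-olide
Product: 17 6α-hydroxy-13-nor-4βH,5αH,7αH-eudesm-1-en-12,8α-olide
Conditions: SmI2, THF–MeOH, 0 °C; pH 7 buffer quench
Reagents that add atoms: none
Why: Single-electron ketone reduction; protonation of the ketyl-derived carbanion should place hydrogen axial (β) and give the more stable equatorial 6α-alcohol, the outcome of dissolving-metal reductions of hindered decalones, while the γ-lactone and alkene are inert to SmI2 without an amine additive.

Step 10
Reactants: 17 6α-hydroxy-13-nor-4βH,5αH,7αH-eudesm-1-en-12,8α-olide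
Product: 18 6α-(tert-butyldimethylsilyloxy)-13-nor-4βH,5αH,7αH-eudesm-1-en-12,8α-olide
Conditions: TBSOTf, 2,6-lutidine, CH2Cl2, −78 → 0 °C
Reagents that add atoms: tert-butyldimethylsilyl triflate, CC(C)(C)[Si](C)(C)OS(=O)(=O)C(F)(F)F
Why: Silylation of the hindered secondary alcohol with the silyl triflate; capping O6 at once also blocks lactone migration from O8 to O6.

Step 11
Reactants: 18 6α-(tert-butyldimethylsilyloxy)-13-nor-4βH,5αH,7αH-eudesm-1-en-12,8α-olide
Product: 20 6α-(tert-butyldimethylsilyloxy)-2α-hydroxy-13-nor-4βH,5αH,7αH-eudesman-12,8α-olide, via alkylborane 19 (not isolated)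
Conditions: 9-BBN, THF, 60 °C; then H2O2, pH 7 phosphate buffer, 0 °C → rt
Reagents that add atoms: hydrogen peroxide, OO
Why: Hydroboration–oxidation; boron should add to C2, away from the quaternary C10, from the α face opposite the axial C14, and oxidation proceeds with retention (the C2 configuration is erased in the next step).

Step 12
Reactants: 20 6α-(tert-butyldimethylsilyloxy)-2α-hydroxy-13-nor-4βH,5αH,7αH-eudesman-12,8α-olide
Product: 22 6α-(tert-butyldimethylsilyloxy)-2-oxo-13-nor-5αH,7αH-eudesm-3-en-12,8α-olide, via 2-ketone 21 (not isolated)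
Conditions: IBX (4 equiv), DMSO, 25 → 75 °C
Reagents that add atoms: none
Why: IBX oxidises the alcohol and then dehydrogenates the ketone through its enol; only the C3 enol has a β-hydrogen (C10 is quaternary), so the C3=C4 enone is the single possible regioisomer and the C4 relay stereocentre is removed.

Step 13
Reactants: 22 6α-(tert-butyldimethylsilyloxy)-2-oxo-13-nor-5αH,7αH-eudesm-3-en-12,8α-olide
Product: 23 6α-(tert-butyldimethylsilyloxy)-2-(triethylsilyloxy)-13-nor-5αH,7αH-eudesma-1,3-dien-12,8α-olide
Conditions: LDA (1.05 equiv), THF, −78 °C; TESCl, −78 °C; Et3N-buffered work-up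
Reagents that add atoms: chlorotriethylsilane, CC[Si](Cl)(CC)CC
Why: Kinetic deprotonation of the enone at C1 gives the cross-conjugated dienolate, which is O-silylated; the lactone α-protons are several pK units less acidic and no acrylate is present to intercept the amide base.

Step 14
Reactants: 23 6α-(tert-butyldimethylsilyloxy)-2-(triethylsilyloxy)-13-nor-5αH,7αH-eudesma-1,3-dien-12,8α-olide
Product: 24 (1(10)E,2E,4E)-6α-(tert-butyldimethylsilyloxy)-2-(triethylsilyloxy)-13-nor-7αH-germacra-1(10),2,4-trien-12,8α-olide
Conditions: hν (254 nm, quartz), degassed pentane–Et2O, −78 °C, stopped at partial conversion; kept cold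
Reagents that add atoms: none
Why: Excitation of the 2-silyloxycyclohexa-1,3-diene, the only chromophore absorbing at this wavelength, triggers a conrotatory 6π electrocyclic ring opening that cleaves the C5–C10 σ-bond. The closest known reaction type is the photochemical opening of trans-fused hexalin 1,3-dienes to cyclodeca-1,3,5-trienes (provitamin D to previtamin D, eudesmane dienes to germacratrienes). No ring is closed by bond formation: the ten-membered ring appears when the bond shared by the two six-membered rings breaks. No stereocentre is created; C6, C7 and C8 are untouched and C5 and C10 become sp2. The geometry of both new trisubstituted alkenes follows from the trans ring fusion: conrotation turns C6 and C9, which lie on opposite faces, outward, the only sense the four-carbon bridge should allow, and H5 and C14 inward, giving 1(10)E and 4E. The C2=C3 bond stays cis within the ring (CIP descriptor E because of the silyloxy group). The selectivity needed is formation of 24 without secondary photoreaction of the triene, thermal disrotatory reclosure or a 1,7-hydrogen shift. Low temperature, partial conversion and immediate cold cleavage of the enol ether in step 15 should secure it, and unreacted 23 returns as enone 22 in that step.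

Step 15
Reactants: 24 (1(10)E,2E,4E)-6α-(tert-butyldimethylsilyloxy)-2-(triethylsilyloxy)-13-nor-7αH-germacra-1(10),2,4-trien-12,8α-olide
Product: 25 (1(10)E,4E)-6α-(tert-butyldimethylsilyloxy)-2-oxo-13-nor-7αH-germacra-1(10),4-dien-12,8α-olide
Conditions: TBAF, AcOH (1:1.2), THF, −78 °C
Reagents that add atoms: none
Why: Fluoride cleaves the silyl enol ether and the dienolate is protonated kinetically at C3 (α), which removes the central alkene and leaves the C2 ketone conjugated only with C1=C10; the secondary TBS ether survives and the cold buffer avoids isomerisation of C4=C5 into conjugation.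

Step 16
Reactants: 25 (1(10)E,4E)-6α-(tert-butyldimethylsilyloxy)-2-oxo-13-nor-7αH-germacra-1(10),4-dien-12,8α-olide
Product: 26 (1(10)E,4E)-6α-(tert-butyldimethylsilyloxy)-2β-hydroxy-13-nor-7αH-germacra-1(10),4-dien-12,8α-olide
Conditions: NaBH4, CeCl3·7H2O, MeOH, −78 °C
Reagents that add atoms: none
Why: Luche 1,2-reduction; the enone plane stands perpendicular to the ring with its inner face covered, so hydride should enter from the periphery and leave the hydroxyl pseudo-axial on the β face (2R), the epimer that is inverted in step 19.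

Step 17
Reactants: 26 (1(10)E,4E)-6α-(tert-butyldimethylsilyloxy)-2β-hydroxy-13-nor-7αH-germacra-1(10),4-dien-12,8α-olide
Product: 27 (1(10)E,4E)-6α-(tert-butyldimethylsilyloxy)-13-(dimethylamino)-2β-hydroxy-7αH,11ξH-germacra-1(10),4-dien-12,8α-olide
Conditions: LDA (2.3 equiv), THF, −78 °C; CH2=NMe2+ I−, −78 → 0 °C
Reagents that add atoms: N,N-dimethylmethyleneiminium iodide, C=[N+](C)C.[I-]
Why: Mannich reaction of the lactone enolate (formed beside the C2 alkoxide) with Eschenmoser's salt introduces C13; the C11 configuration is lost in the next step.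

Step 18
Reactants: 27 (1(10)E,4E)-6α-(tert-butyldimethylsilyloxy)-13-(dimethylamino)-2β-hydroxy-7αH,11ξH-germacra-1(10),4-dien-12,8α-olide
Product: 29 (1(10)E,4E)-6α-(tert-butyldimethylsilyloxy)-2β-hydroxy-7αH-germacra-1(10),4,11(13)-trien-12,8α-olide, via ammonium iodide 28 (not isolated)
Conditions: MeI, THF–MeOH, rt; then aq. NaHCO3, CH2Cl2, rt
Reagents that add atoms: none
Why: N-Methylation followed by E1cB loss of trimethylamine gives the exocyclic methylene under conditions that leave the alcohol and the diene alone.

Step 19
Reactants: 29 (1(10)E,4E)-6α-(tert-butyldimethylsilyloxy)-2β-hydroxy-7αH-germacra-1(10),4,11(13)-trien-12,8α-olide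
Product: 30 (1(10)E,4E)-2α-acetoxy-6α-(tert-butyldimethylsilyloxy)-7αH-germacra-1(10),4,11(13)-trien-12,8α-olide
Conditions: PPh3, DIAD (betaine preformed), AcOH, toluene, −20 → 0 °C
Reagents that add atoms: acetic acid, CC(=O)O
Why: Mitsunobu reaction; acetate displaces the oxyphosphonium group by SN2 with inversion and gives the pseudo-equatorial 2α (2S) acetate, and preforming the betaine keeps free phosphine away from the acrylate.

Step 20
Reactants: 30 (1(10)E,4E)-2α-acetoxy-6α-(tert-butyldimethylsilyloxy)-7αH-germacra-1(10),4,11(13)-trien-12,8α-olide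
Product: 31 (1(10)E,4E)-2α-acetoxy-6α-hydroxy-7αH-germacra-1(10),4,11(13)-trien-12,8α-olide
Conditions: HF·pyridine, pyridine (excess), THF, 0 °C → rt
Reagents that add atoms: none
Why: Fluoride-mediated cleavage of the allylic silyl ether; the pyridine buffer should prevent acid-induced transannular cyclisation and the acetate and acrylate are inert.

Step 21
Reactants: 31 (1(10)E,4E)-2α-acetoxy-6α-hydroxy-7αH-germacra-1(10),4,11(13)-trien-12,8α-olide
Product: 32 (1(10)E)-2α-acetoxy-4α,5β-epoxy-6α-hydroxy-7αH-germacra-1(10),11(13)-dien-12,8α-olide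
Conditions: VO(acac)2 (5 mol %), t-BuOOH (decane), CH2Cl2, 0 °C
Reagents that add atoms: tert-butyl hydroperoxide, CC(C)(C)OO
Why: Vanadium-catalysed hydroxyl-directed epoxidation of the allylic alcohol; allylic 1,3-strain keeps H6 in the alkene plane and O6 on the outer face, so oxygen should be delivered to that face and give the 4R,5R epoxide, while C1=C10 (its allylic oxygen acetylated) and the acrylate do not react.

Step 22
Reactants: 32 (1(10)E)-2α-acetoxy-4α,5β-epoxy-6α-hydroxy-7αH-germacra-1(10),11(13)-dien-12,8α-olide
Product: 33 (2S,4R,5R,6S,7R,8S)-2α,6α-diacetoxy-4α,5β-epoxygermacra-1(10)E,11(13)-dien-12,8α-olide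
Conditions: Ac2O, DMAP (cat.), Et3N, CH2Cl2, 0 °C
Reagents that add atoms: acetic anhydride, CC(=O)OC(C)=O
Why: DMAP-catalysed acetylation of the C6 hydroxyl under mild base, which the epoxide and acrylate tolerate and which is faster than lactone migration.

## Compound list

1 | ethyl acetoacetate | CCOC(=O)CC(C)=O | starting material
2 | (E)-pent-3-en-2-one | C/C=C/C(C)=O | starting material
3 | ethyl (3R)-2-acetyl-3-methyl-5-oxohexanoate (C2 epimers) | CCOC(=O)C(C(C)=O)[C@H](C)CC(C)=O | intermediate
4 | ethyl (1S,6R)-2,6-dimethyl-4-oxocyclohex-2-ene-1-carboxylate | CCOC(=O)[C@@H]1C(C)=CC(=O)C[C@H]1C | intermediate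
5 | ethyl (1S,4S,6R)-4-hydroxy-2,6-dimethylcyclohex-2-ene-1-carboxylate | CCOC(=O)[C@@H]1C(C)=C[C@@H](O)C[C@H]1C | intermediate
6 | ethyl vinyl ether | C=COCC | starting material
7 | ethyl (1S,4S,6R)-4-(ethenyloxy)-2,6-dimethylcyclohex-2-ene-1-carboxylate | CCOC(=O)[C@@H]1C(C)=C[C@@H](OC=C)C[C@H]1C | intermediate
8 | ethyl (1S,2S,6R)-2,6-dimethyl-2-(2-oxoethyl)cyclohex-3-ene-1-carboxylate | CCOC(=O)[C@@H]1[C@@](C)(CC=O)C=CC[C@H]1C | intermediate
9 | ethyl (1S,2S,6R)-2-(1,3-dioxolan-2-ylmethyl)-2,6-dimethylcyclohex-3-ene-1-carboxylate | CCOC(=O)[C@@H]1[C@@](C)(CC2OCCO2)C=CC[C@H]1C | intermediate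
10 | (1S,2S,6R)-2-(1,3-dioxolan-2-ylmethyl)-N-methoxy-N,2,6-trimethylcyclohex-3-ene-1-carboxamide | CON(C)C(=O)[C@@H]1[C@@](C)(CC2OCCO2)C=CC[C@H]1C | intermediate
11 | 1-[(1S,2S,6R)-2-(1,3-dioxolan-2-ylmethyl)-2,6-dimethylcyclohex-3-en-1-yl]ethan-1-one | CC(=O)[C@@H]1[C@@](C)(CC2OCCO2)C=CC[C@H]1C | intermediate
12 | ethyl bromoacetate | CCOC(=O)CBr | starting material
13 | ethyl 4-[(1S,2S,6R)-2-(1,3-dioxolan-2-ylmethyl)-2,6-dimethylcyclohex-3-en-1-yl]-4-oxobutanoate | CCOC(=O)CCC(=O)[C@@H]1[C@@](C)(CC2OCCO2)C=CC[C@H]1C | intermediate
14 | ethyl 4-[(1S,2S,6R)-2,6-dimethyl-2-(2-oxoethyl)cyclohex-3-en-1-yl]-4-oxobutanoate | CCOC(=O)CCC(=O)[C@@H]1[C@@](C)(CC=O)C=CC[C@H]1C | intermediate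
15 | ethyl 8α-hydroxy-6-oxo-13-nor-4βH,5αH,7αH-eudesm-1-en-12-oate | CCOC(=O)C[C@@H]1[C@@H](O)C[C@@]2(C)C=CC[C@@H](C)[C@@H]2C1=O | intermediate
16 | 6-oxo-13-nor-4βH,5αH,7αH-eudesm-1-en-12,8α-olide | C1C(=O)O[C@H]2C[C@@]3(C)C=CC[C@@H](C)[C@@H]3C(=O)[C@H]12 | intermediate
17 | 6α-hydroxy-13-nor-4βH,5αH,7αH-eudesm-1-en-12,8α-olide | C1C(=O)O[C@H]2C[C@@]3(C)C=CC[C@@H](C)[C@@H]3[C@@H](O)[C@H]12 | intermediate
18 | 6α-(tert-butyldimethylsilyloxy)-13-nor-4βH,5αH,7αH-eudesm-1-en-12,8α-olide | C1C(=O)O[C@H]2C[C@@]3(C)C=CC[C@@H](C)[C@@H]3[C@@H](O[Si](C)(C)C(C)(C)C)[C@H]12 | intermediate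
19 | 2α-(9-borabicyclo[3.3.1]nonan-9-yl)-6α-(tert-butyldimethylsilyloxy)-13-nor-4βH,5αH,7αH-eudesman-12,8α-olide | C1C(=O)O[C@H]2C[C@@]3(C)C[C@@H](B4C5CCCC4CCC5)C[C@@H](C)[C@@H]3[C@@H](O[Si](C)(C)C(C)(C)C)[C@H]12 | intermediate
20 | 6α-(tert-butyldimethylsilyloxy)-2α-hydroxy-13-nor-4βH,5αH,7αH-eudesman-12,8α-olide | C1C(=O)O[C@H]2C[C@@]3(C)C[C@@H](O)C[C@@H](C)[C@@H]3[C@@H](O[Si](C)(C)C(C)(C)C)[C@H]12 | intermediate
21 | 6α-(tert-butyldimethylsilyloxy)-2-oxo-13-nor-4βH,5αH,7αH-eudesman-12,8α-olide | C1C(=O)O[C@H]2C[C@@]3(C)CC(=O)C[C@@H](C)[C@@H]3[C@@H](O[Si](C)(C)C(C)(C)C)[C@H]12 | intermediate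
22 | 6α-(tert-butyldimethylsilyloxy)-2-oxo-13-nor-5αH,7αH-eudesm-3-en-12,8α-olide | C1C(=O)O[C@H]2C[C@@]3(C)CC(=O)C=C(C)[C@@H]3[C@@H](O[Si](C)(C)C(C)(C)C)[C@H]12 | intermediate
23 | 6α-(tert-butyldimethylsilyloxy)-2-(triethylsilyloxy)-13-nor-5αH,7αH-eudesma-1,3-dien-12,8α-olide | C1C(=O)O[C@H]2C[C@@]3(C)C=C(O[Si](CC)(CC)CC)C=C(C)[C@@H]3[C@@H](O[Si](C)(C)C(C)(C)C)[C@H]12 | intermediate
24 | (1(10)E,2E,4E)-6α-(tert-butyldimethylsilyloxy)-2-(triethylsilyloxy)-13-nor-7αH-germacra-1(10),2,4-trien-12,8α-olide (C2=C3 cis within the ring) | C1C(=O)O[C@H]2C/C(C)=C/C(O[Si](CC)(CC)CC)=C\C(C)=C\[C@@H](O[Si](C)(C)C(C)(C)C)[C@H]12 | intermediate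
25 | (1(10)E,4E)-6α-(tert-butyldimethylsilyloxy)-2-oxo-13-nor-7αH-germacra-1(10),4-dien-12,8α-olide | C1C(=O)O[C@H]2C/C(C)=C/C(=O)C/C(C)=C/[C@@H](O[Si](C)(C)C(C)(C)C)[C@H]12 | intermediate
26 | (1(10)E,4E)-6α-(tert-butyldimethylsilyloxy)-2β-hydroxy-13-nor-7αH-germacra-1(10),4-dien-12,8α-olide (2R) | C1C(=O)O[C@H]2C/C(C)=C/[C@H](O)C/C(C)=C/[C@@H](O[Si](C)(C)C(C)(C)C)[C@H]12 | intermediate
27 | (1(10)E,4E)-6α-(tert-butyldimethylsilyloxy)-13-(dimethylamino)-2β-hydroxy-7αH,11ξH-germacra-1(10),4-dien-12,8α-olide | CN(C)CC1C(=O)O[C@H]2C/C(C)=C/[C@H](O)C/C(C)=C/[C@@H](O[Si](C)(C)C(C)(C)C)[C@H]12 | intermediate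
28 | trimethylammonium iodide derived from 27 (N-methylated at the C13 amine) | C[N+](C)(C)CC1C(=O)O[C@H]2C/C(C)=C/[C@H](O)C/C(C)=C/[C@@H](O[Si](C)(C)C(C)(C)C)[C@H]12.[I-] | intermediate
29 | (1(10)E,4E)-6α-(tert-butyldimethylsilyloxy)-2β-hydroxy-7αH-germacra-1(10),4,11(13)-trien-12,8α-olide | C=C1C(=O)O[C@H]2C/C(C)=C/[C@H](O)C/C(C)=C/[C@@H](O[Si](C)(C)C(C)(C)C)[C@H]12 | intermediate
30 | (1(10)E,4E)-2α-acetoxy-6α-(tert-butyldimethylsilyloxy)-7αH-germacra-1(10),4,11(13)-trien-12,8α-olide (2S) | C=C1C(=O)O[C@H]2C/C(C)=C/[C@@H](OC(C)=O)C/C(C)=C/[C@@H](O[Si](C)(C)C(C)(C)C)[C@H]12 | intermediate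
31 | (1(10)E,4E)-2α-acetoxy-6α-hydroxy-7αH-germacra-1(10),4,11(13)-trien-12,8α-olide | C=C1C(=O)O[C@H]2C/C(C)=C/[C@@H](OC(C)=O)C/C(C)=C/[C@@H](O)[C@H]12 | intermediate
32 | (1(10)E)-2α-acetoxy-4α,5β-epoxy-6α-hydroxy-7αH-germacra-1(10),11(13)-dien-12,8α-olide (4R,5R) | C=C1C(=O)O[C@H]2C/C(C)=C/[C@@H](OC(C)=O)C[C@@]3(C)O[C@@H]3[C@@H](O)[C@H]12 | intermediate
33 | (2S,4R,5R,6S,7R,8S)-2α,6α-diacetoxy-4α,5β-epoxygermacra-1(10)E,11(13)-dien-12,8α-olide (CNP0270851.2) | C=C1C(=O)O[C@H]2C/C(C)=C/[C@@H](OC(C)=O)C[C@@]3(C)O[C@@H]3[C@@H](OC(C)=O)[C@H]12 | target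

## Step count and risk

Total step count: 22. Longest linear sequence: 22 steps (the route is linear from 1 and 2).

**Step 14 (key step).** The triene absorbs in the same region as the diene, so a photostationary mixture and secondary photoreactions can limit the amount of 24. The triethylsilyl trienol ether may also be lost before cleavage through thermal reclosure, a 1,7-hydrogen shift or adventitious hydrolysis with γ-protonation. The fallback sets out from enone 22. Its kinetic enolate would be trapped with TIPSOTf as the triisopropylsilyl dienol ether F1, which is robust enough for irradiation to low conversion in a cooled flow cell. The triisopropylsilyl trienol ether F2 would be separated from unreacted F1 on cold, base-washed silica, and F1 recycled. Cleavage of F2 with TBAF/AcOH at −78 °C returns to ketone 25.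

**Step 9.** Poor facial selectivity is the main risk: hydrogen delivered to the less hindered α face gives the axial 6β-alcohol. Lactone migration from O8 to O6 through the samarium alkoxide is the second. The fallback sets out from 16. NaBH4 should attack equatorially and give the 6β-alcohol F3. Mitsunobu reaction of F3 with chloroacetic acid would invert C6 to the 6α-chloroacetate F4. Removal of the chloroacetyl group with thiourea/NaHCO3 in ethanol, without an alkoxide, returns to 17.

**Step 16.** The facial selectivity of hydride addition to a flexible ten-membered enone may be the reverse of that expected, or low. The fallback sets out from 25 and keeps C2 adjustable. If reduction gives the 2α-alcohol F7, it would be carried through the same Mannich reaction (amine F8), methylation (ammonium iodide F9) and elimination to the methylene lactone 2α-alcohol F10. (R)-Me-CBS with catecholborane is the reagent-controlled way to reach F7. F10 would be acetylated with Ac2O/DMAP, with retention instead of Mitsunobu inversion, and the route rejoined at 30.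

**Step 8.** Loss of water from the aldol adduct by E1cB to the conjugated enone, or epimerisation at C5 to the cis-fused decalin, may compete with trapping as the lactone. The fallback sets out from 13. After acetal hydrolysis to 14, the condensation would be driven to completion (p-TsOH, benzene, reflux) to give the enone ester F5. Nucleophilic epoxidation (t-BuOOH, DBU) from the α face, opposite the axial C14, would give the 7α,8α-epoxy ketone F6. SmI2 would then cleave the C7–O bond to the 8α-hydroxy ketone 15, which lactonises (PPTS) and rejoins the route at 16.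

**Step 1.** Insufficient enantioselectivity, or erosion of it by retro-Michael reaction during the annulation, would compromise every later compound. The fallback sets out from 1 and 2. Annulation with pyrrolidinium acetate would give 4 together with its mirror image F12, through 3 and the enantiomeric adduct F11. Luche reduction would give 5 and its enantiomer F13. A lipase (CAL-B, vinyl acetate) should acylate the (4R)-alcohol F13 to the acetate F14 and leave 5, which is separated and rejoins the route at 5.

## Further compounds

F1 | step 14 | 6α-(tert-butyldimethylsilyloxy)-2-(triisopropylsilyloxy)-13-nor-5αH,7αH-eudesma-1,3-dien-12,8α-olide | C1C(=O)O[C@H]2C[C@@]3(C)C=C(O[Si](C(C)C)(C(C)C)C(C)C)C=C(C)[C@@H]3[C@@H](O[Si](C)(C)C(C)(C)C)[C@H]12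
F2 | step 14 | (1(10)E,2E,4E)-6α-(tert-butyldimethylsilyloxy)-2-(triisopropylsilyloxy)-13-nor-7αH-germacra-1(10),2,4-trien-12,8α-olide | C1C(=O)O[C@H]2C/C(C)=C/C(O[Si](C(C)C)(C(C)C)C(C)C)=C\C(C)=C\[C@@H](O[Si](C)(C)C(C)(C)C)[C@H]12
F3 | step 9 | 6β-hydroxy-13-nor-4βH,5αH,7αH-eudesm-1-en-12,8α-olide | C1C(=O)O[C@H]2C[C@@]3(C)C=CC[C@@H](C)[C@@H]3[C@H](O)[C@H]12
F4 | step 9 | 6α-(chloroacetoxy)-13-nor-4βH,5αH,7αH-eudesm-1-en-12,8α-olide | C1C(=O)O[C@H]2C[C@@]3(C)C=CC[C@@H](C)[C@@H]3[C@@H](OC(=O)CCl)[C@H]12
F5 | step 8 | ethyl 6-oxo-13-nor-4βH,5αH-eudesma-1,7-dien-12-oate | CCOC(=O)CC1=CC[C@@]2(C)C=CC[C@@H](C)[C@@H]2C1=O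
F6 | step 8 | ethyl 7α,8α-epoxy-6-oxo-13-nor-4βH,5αH-eudesm-1-en-12-oate | CCOC(=O)C[C@]12O[C@H]1C[C@@]3(C)C=CC[C@@H](C)[C@@H]3C2=O
F7 | step 16 | (1(10)E,4E)-6α-(tert-butyldimethylsilyloxy)-2α-hydroxy-13-nor-7αH-germacra-1(10),4-dien-12,8α-olide | C1C(=O)O[C@H]2C/C(C)=C/[C@@H](O)C/C(C)=C/[C@@H](O[Si](C)(C)C(C)(C)C)[C@H]12
F8 | step 16 | (1(10)E,4E)-6α-(tert-butyldimethylsilyloxy)-13-(dimethylamino)-2α-hydroxy-7αH,11ξH-germacra-1(10),4-dien-12,8α-olide | CN(C)CC1C(=O)O[C@H]2C/C(C)=C/[C@@H](O)C/C(C)=C/[C@@H](O[Si](C)(C)C(C)(C)C)[C@H]12
F9 | step 16 | trimethylammonium iodide derived from F8 | C[N+](C)(C)CC1C(=O)O[C@H]2C/C(C)=C/[C@@H](O)C/C(C)=C/[C@@H](O[Si](C)(C)C(C)(C)C)[C@H]12.[I-]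
F10 | step 16 | (1(10)E,4E)-6α-(tert-butyldimethylsilyloxy)-2α-hydroxy-7αH-germacra-1(10),4,11(13)-trien-12,8α-olide | C=C1C(=O)O[C@H]2C/C(C)=C/[C@@H](O)C/C(C)=C/[C@@H](O[Si](C)(C)C(C)(C)C)[C@H]12
F11 | step 1 | ethyl (3S)-2-acetyl-3-methyl-5-oxohexanoate | CCOC(=O)C(C(C)=O)[C@@H](C)CC(C)=O
F12 | step 1 | ethyl (1R,6S)-2,6-dimethyl-4-oxocyclohex-2-ene-1-carboxylate | CCOC(=O)[C@H]1C(C)=CC(=O)C[C@@H]1C
F13 | step 1 | ethyl (1R,4R,6S)-4-hydroxy-2,6-dimethylcyclohex-2-ene-1-carboxylate | CCOC(=O)[C@H]1C(C)=C[C@H](O)C[C@@H]1C
F14 | step 1 | ethyl (1R,4R,6S)-4-acetoxy-2,6-dimethylcyclohex-2-ene-1-carboxylate | CCOC(=O)[C@H]1C(C)=C[C@H](OC(C)=O)C[C@@H]1C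
A1 | alternative 1 | erythro germacr-1(10)-ene-4,5-diol with masked lactone | [C@H]1(O[Si](C)(C)C(C)(C)C)C/C(C)=C/[C@@H](OCc2ccc(OC)cc2)C[C@@](C)(O)[C@@H](O)[C@@H](OCc2ccc(OC)cc2)[C@@H]1C(=C)CO[Si](C)(C)C(C)(C)C
A2 | alternative 2 | ten-membered (E,E)-diene C10 enol triflate with the C2 ether set | [C@H]1(O[Si](CC)(CC)CC)C/C(OS(=O)(=O)C(F)(F)F)=C/[C@@H](OCc2ccc(OC)cc2)C/C(C)=C/[C@@H](O[Si](C)(C)C(C)(C)C)[C@@H]1C(=C)CO[Si](CC)(CC)CC
A3 | alternative 3 | 2-acetoxy-6-(triethylsilyloxy)germacra-1(10),4-diene with masked lactone | [C@H]1(O[Si](C)(C)C(C)(C)C)C/C(C)=C/[C@@H](OC(C)=O)C/C(C)=C/[C@@H](O[Si](CC)(CC)CC)[C@@H]1C(=C)CO[Si](C)(C)C(C)(C)C
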